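## Plan

1. The target is a trans-fused hydroazulene: five-membered ring C1–C2–C3–C3a–C8a, seven-membered ring C3a–C4–C5–C6–C7–C8–C8a. H-3a, H-4 and 3-OH lie on one face; 8a-CH3, 3-isopropyl and the 4-acyloxy group lie on the other.
2. Cuts: first the C4–O ester bond. Then C4–H and C3a–H go back to a C3a=C4 silyl enol ether, and C6–CH3 to C6–CO2Me. Then C8–C8a is cut by a retro-Cope step, and C4–C5/C5–C6 by retro-cyclopropanation, to a 2-siloxydiene and methyl 2-diazobut-3-enoate. The diene goes back to (R)-terpinen-4-ol by ring contraction.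
3. Enabling feature: the C6=C7 alkene and the C4 oxygen flank the C8–C8a bond. C6=C7–C8–C8a–C3a=C4(O)–C5 is therefore the enol form of a cyclohepta-1,4-diene, the Cope retron of a cis-divinylcyclopropane (C4, C5, C6), whose ring strain drives formation of the quaternary C8a.
4. Forward order: the five-membered ring is made first (ozonolysis/aldol contraction of the terpene), the seven-membered ring follows in one operation from diene and vinyl carbenoid, then redox adjustment and acylation.
5. Stereochemistry: C3 comes from the chiral pool. C8a comes from the catalyst-controlled cyclopropanation, relayed through the boat Cope transition state and reinforced by C3. C3a is set by α-face protonation and C4 by hydroxyl-directed hydride delivery.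

Key step: step 10

Assumption: the (S)-DOSP ligand set is taken to give the (8aR) product by the accepted model for cyclopropanation with donor/acceptor carbenoids; should the sense prove opposite, the antipodal complex Rh2(R-DOSP)4 is used without other change.

## Route

Step 1
Reactants: 1 (R)-(−)-terpinen-4-ol
Product: 2 triethyl{[(1R)-4-methyl-1-(propan-2-yl)cyclohex-3-en-1-yl]oxy}silane
Conditions: TESOTf, 2,6-lutidine, CH2Cl2, 0 °C
Reagents that add atoms: triethylsilyl trifluoromethanesulfonate (TESOTf), CC[Si](CC)(CC)OS(=O)(=O)C(F)(F)F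
Why: Silylation of a tertiary alcohol with a silyl triflate and a hindered base is standard and masks the hydroxyl for the carbonyl and carbenoid chemistry that follows; the C3 stereocentre of the target is carried unchanged from the terpene.

Step 2
Reactants: 2 triethyl{[(1R)-4-methyl-1-(propan-2-yl)cyclohex-3-en-1-yl]oxy}silane
Product: 4 (3R)-6-oxo-3-(propan-2-yl)-3-(triethylsilyloxy)heptanal, via ozonide 3 (not isolated)
Conditions: O3, CH2Cl2, −78 °C; then PPh3, −78 °C → rt
Reagents that add atoms: ozone, [O-][O+]=O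
Why: Ozonolysis with reductive work-up cleaves the only alkene to the 1,6-keto aldehyde without touching the silyl ether or the stereocentre.

Step 3
Reactants: 4 (3R)-6-oxo-3-(propan-2-yl)-3-(triethylsilyloxy)heptanal
Product: 5 (5S)-2-methyl-5-(propan-2-yl)-5-(triethylsilyloxy)cyclopent-1-ene-1-carbaldehyde
Conditions: Bn2NH2+ CF3CO2− (0.2 equiv), benzene, 50 °C
Reagents that add atoms: none
Why: Amine-salt-catalysed intramolecular aldol condensation of a 6-oxoheptanal proceeds through the aldehyde enamine attacking the methyl ketone (five-membered ring closure) and dehydrates to the cyclopentenecarbaldehyde, the classical cyclohexene-to-cyclopentene contraction of terpenes; no new stereocentre is formed.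

Step 4
Reactants: 5 (5S)-2-methyl-5-(propan-2-yl)-5-(triethylsilyloxy)cyclopent-1-ene-1-carbaldehyde
Product: 6 1-[(5S)-2-methyl-5-(propan-2-yl)-5-(triethylsilyloxy)cyclopent-1-en-1-yl]ethan-1-ol (both carbinol epimers)
Conditions: MeMgBr, THF, −78 → 0 °C
Reagents that add atoms: methylmagnesium bromide, C[Mg]Br
Why: Grignard 1,2-addition to the hindered enal supplies the carbon that becomes C5; the new carbinol centre is removed in the next step, so its configuration is irrelevant.

Step 5
Reactants: 6 1-[(5S)-2-methyl-5-(propan-2-yl)-5-(triethylsilyloxy)cyclopent-1-en-1-yl]ethan-1-ol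
Product: 7 1-[(5S)-2-methyl-5-(propan-2-yl)-5-(triethylsilyloxy)cyclopent-1-en-1-yl]ethan-1-one
Conditions: Dess–Martin periodinane, NaHCO3, CH2Cl2, 0 °C → rt
Reagents that add atoms: none
Why: Dess–Martin oxidation of a secondary allylic alcohol to the enone is mild enough for the silyl ether and the tetrasubstituted alkene.

Step 6
Reactants: 7 1-[(5S)-2-methyl-5-(propan-2-yl)-5-(triethylsilyloxy)cyclopent-1-en-1-yl]ethan-1-one
Product: 8 tert-butyl(dimethyl)({1-[(5S)-2-methyl-5-(propan-2-yl)-5-(triethylsilyloxy)cyclopent-1-en-1-yl]ethenyl}oxy)silane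
Conditions: TBSOTf, Et3N, CH2Cl2, −78 → 0 °C
Reagents that add atoms: tert-butyldimethylsilyl trifluoromethanesulfonate (TBSOTf), CC(C)(C)[Si](C)(C)OS(=O)(=O)C(F)(F)F
Why: Soft enolisation of the methyl ketone at its methyl group (silyl enol ether formation) gives the cross-conjugated 2-siloxydiene, since the twisted, fully substituted enone disfavours γ-deprotonation.

Step 7
Reactants: 9 methyl acetoacetate
Product: 10 methyl 2-diazo-3-oxobutanoate
Conditions: p-ABSA, Et3N, MeCN, 0 °C → rt
Reagents that add atoms: 4-acetamidobenzenesulfonyl azide (p-ABSA), CC(=O)Nc1ccc(cc1)S(=O)(=O)N=[N+]=[N-]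
Why: Regitz diazo transfer to an active methylene compound is a standard, high-yielding reaction.

Step 8
Reactants: 10 methyl 2-diazo-3-oxobutanoate
Product: 11 methyl 2-diazo-3-hydroxybutanoate (racemic)
Conditions: NaBH4, MeOH, 0 °C
Reagents that add atoms: none
Why: Borohydride reduces the ketone chemoselectively and leaves the stabilised diazo ester intact; the carbinol centre is lost in the next step.

Step 9
Reactants: 11 methyl 2-diazo-3-hydroxybutanoate
Product: 12 methyl 2-diazobut-3-enoate
Conditions: POCl3, Et3N, CH2Cl2, 0 °C → rt; kept cold in solution and used at once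
Reagents that add atoms: none
Why: Dehydration through the dichlorophosphate (base-induced elimination) is the established entry to the parent vinyldiazoacetate, which is used immediately because it slowly cyclises to a pyrazole.

Step 10
Reactants: 8 tert-butyl(dimethyl)({1-[(5S)-2-methyl-5-(propan-2-yl)-5-(triethylsilyloxy)cyclopent-1-en-1-yl]ethenyl}oxy)silane; 12 methyl 2-diazobut-3-enoate
Product: 14 methyl (3S,8aR)-4-(tert-butyldimethylsilyloxy)-8a-methyl-3-(propan-2-yl)-3-(triethylsilyloxy)-1,2,3,5,8,8a-hexahydroazulene-6-carboxylate, via cis-divinylcyclopropane 13 (not isolated)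
Conditions: Rh2(S-DOSP)4 [dirhodium tetrakis((S)-N-(4-dodecylbenzenesulfonyl)prolinate)] (1 mol %), hexanes, −40 °C, slow addition of 12; then rt and, if needed, toluene, 80 °C
Reagents that add atoms: none
Why: The dirhodium carbenoid from 12 cyclopropanates the unhindered, electron-rich terminal enol ether alkene of 8 (future C5=C4) to give cis-divinylcyclopropane 13, whose two alkenyl arms (C6–C7=C8 and C4–C3a=C8a) are then joined at C8–C8a by a [3,3]-sigmatropic (Cope) shift through the boat transition state, the strain of the three-membered ring paying for the new quaternary centre. The closest known reaction type is the tandem cyclopropanation/Cope rearrangement (formal [4+3] cycloaddition) of vinyldiazoacetates with dienes, 2-siloxydienes included. The seven-membered ring is closed in a concerted pericyclic mode, a three-carbon plus four-carbon annulation in which the C4–C6 cyclopropane bond is cleaved. The only new stereocentre, C8a, follows stereospecifically from the cyclopropane configuration, which the chiral carboxylate ligands fix during cyclopropanation; the C3 centre reinforces it because in this pairing the vinyl terminus reaches C8a on the cyclopentene face anti to the isopropyl group. The step needs site selectivity for the terminal enol ether over the tetrasubstituted ring alkene (secured by sterics and electron density), reaction at the carbenoid carbon and not at the vinyl terminus (hydrocarbon solvent, carboxylate catalyst), and a cis arrangement of the two alkenyl groups (the donor vinyl group and the larger alkene substituent end up cis, and any trans isomer can equilibrate through the weak donor–acceptor C4–C6 bond on warming).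

Step 11
Reactants: 14 methyl (3S,8aR)-4-(tert-butyldimethylsilyloxy)-8a-methyl-3-(propan-2-yl)-3-(triethylsilyloxy)-1,2,3,5,8,8a-hexahydroazulene-6-carboxylate
Product: 15 [(3S,8aR)-4-(tert-butyldimethylsilyloxy)-8a-methyl-3-(propan-2-yl)-3-(triethylsilyloxy)-1,2,3,5,8,8a-hexahydroazulen-6-yl]methanol
Conditions: iBu2AlH (2.5 equiv), CH2Cl2, −78 °C; aq. KNaC4H4O6 work-up
Reagents that add atoms: none
Why: 1,2-Reduction of the conjugated ester to the allylic alcohol with iBu2AlH leaves the hindered silyl enol ether and the silyl ether untouched.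

Step 12
Reactants: 15 [(3S,8aR)-4-(tert-butyldimethylsilyloxy)-8a-methyl-3-(propan-2-yl)-3-(triethylsilyloxy)-1,2,3,5,8,8a-hexahydroazulen-6-yl]methanol
Product: 17 tert-butyl{[(3S,8aR)-6,8a-dimethyl-3-(propan-2-yl)-3-(triethylsilyloxy)-1,2,3,5,8,8a-hexahydroazulen-4-yl]oxy}dimethylsilane, via allylic mesylate 16 (not isolated)
Conditions: MsCl, Et3N, THF, −20 °C; then LiEt3BH, −20 → 0 °C
Reagents that add atoms: methanesulfonyl chloride, CS(=O)(=O)Cl (its atoms are carried only by intermediate 16)
Why: Sulfonylation followed by SN2 hydride displacement at the primary allylic carbon converts CH2OH into the C6 methyl group with the C6=C7 alkene left in place, since direct attack at the primary carbon outruns SN2′ attack at the ring carbon.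

Step 13
Reactants: 17 tert-butyl{[(3S,8aR)-6,8a-dimethyl-3-(propan-2-yl)-3-(triethylsilyloxy)-1,2,3,5,8,8a-hexahydroazulen-4-yl]oxy}dimethylsilane
Product: 18 (3S,3aR,8aR)-3-hydroxy-6,8a-dimethyl-3-(propan-2-yl)-2,3,3a,5,8,8a-hexahydroazulen-4(1H)-one
Conditions: HF·pyridine, pyridine, THF, 0 °C → rt
Reagents that add atoms: none
Why: Buffered fluoride cleaves the silyl enol ether and the triethylsilyl ether, and kinetic protonation of the enol at C3a should occur on the α face, opposite the flanking C3 isopropyl and C8a methyl groups, which sets the trans ring fusion under conditions too mild to enolise the product or move the β,γ-alkene.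

Step 14
Reactants: 18 (3S,3aR,8aR)-3-hydroxy-6,8a-dimethyl-3-(propan-2-yl)-2,3,3a,5,8,8a-hexahydroazulen-4(1H)-one
Product: 19 (3S,3aS,4R,8aR)-6,8a-dimethyl-3-(propan-2-yl)-1,2,3,3a,4,5,8,8a-octahydroazulene-3,4-diol
Conditions: Me4NBH(OAc)3, MeCN/AcOH (1:1), −30 °C
Reagents that add atoms: none
Why: In this Evans–Saksena reduction the C3 hydroxyl binds boron and delivers hydride intramolecularly to the α face of the C4 ketone, giving the 3,4-anti diol with the C4 oxygen on the β face, the same face selectivity that sterics (isopropyl and 8a-methyl on the β face) would give to an external hydride.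

Step 15
Reactants: 19 (3S,3aS,4R,8aR)-6,8a-dimethyl-3-(propan-2-yl)-1,2,3,3a,4,5,8,8a-octahydroazulene-3,4-diol; 20 4-acetoxybenzoyl chloride
Product: 21 (3S,3aS,4R,8aR)-3-hydroxy-6,8a-dimethyl-3-(propan-2-yl)-1,2,3,3a,4,5,8,8a-octahydroazulen-4-yl 4-(acetyloxy)benzoate
Conditions: Et3N, DMAP (cat.), CH2Cl2, 0 °C → rt
Reagents that add atoms: none
Why: DMAP-catalysed acylation occurs only at the secondary C4 hydroxyl because the tertiary C3 hydroxyl is inert under these conditions, and the phenol is carried as its acetate to prevent self-acylation.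

Step 16
Reactants: 21 (3S,3aS,4R,8aR)-3-hydroxy-6,8a-dimethyl-3-(propan-2-yl)-1,2,3,3a,4,5,8,8a-octahydroazulen-4-yl 4-(acetyloxy)benzoate
Product: 22 (3S,3aS,4R,8aR)-3-hydroxy-6,8a-dimethyl-3-(propan-2-yl)-1,2,3,3a,4,5,8,8a-octahydroazulen-4-yl 4-hydroxybenzoate (target)
Conditions: pyrrolidine (2 equiv), CH2Cl2, 0 °C
Reagents that add atoms: none
Why: Aminolysis removes the activated aryl acetate far faster than it attacks the hindered secondary alkyl benzoate, so the phenol is released without loss of the ester or change at any stereocentre.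

## Compound list

1 | (R)-(−)-terpinen-4-ol, (1R)-4-methyl-1-(propan-2-yl)cyclohex-3-en-1-ol | CC1=CC[C@@](O)(C(C)C)CC1 | starting material
2 | triethyl{[(1R)-4-methyl-1-(propan-2-yl)cyclohex-3-en-1-yl]oxy}silane | CC1=CC[C@@](O[Si](CC)(CC)CC)(C(C)C)CC1 | intermediate
3 | secondary ozonide (1,2,4-trioxolane) of 2, mixture at the new centres | CC12CC[C@](O[Si](CC)(CC)CC)(C(C)C)CC(OO1)O2 | intermediate
4 | (3R)-6-oxo-3-(propan-2-yl)-3-(triethylsilyloxy)heptanal | CC(=O)CC[C@](O[Si](CC)(CC)CC)(C(C)C)CC=O | intermediate
5 | (5S)-2-methyl-5-(propan-2-yl)-5-(triethylsilyloxy)cyclopent-1-ene-1-carbaldehyde | O=CC1=C(C)CC[C@]1(O[Si](CC)(CC)CC)C(C)C | intermediate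
6 | 1-[(5S)-2-methyl-5-(propan-2-yl)-5-(triethylsilyloxy)cyclopent-1-en-1-yl]ethan-1-ol, both carbinol epimers | CC(O)C1=C(C)CC[C@]1(O[Si](CC)(CC)CC)C(C)C | intermediate
7 | 1-[(5S)-2-methyl-5-(propan-2-yl)-5-(triethylsilyloxy)cyclopent-1-en-1-yl]ethan-1-one | CC(=O)C1=C(C)CC[C@]1(O[Si](CC)(CC)CC)C(C)C | intermediate
8 | tert-butyl(dimethyl)({1-[(5S)-2-methyl-5-(propan-2-yl)-5-(triethylsilyloxy)cyclopent-1-en-1-yl]ethenyl}oxy)silane | C=C(O[Si](C)(C)C(C)(C)C)C1=C(C)CC[C@]1(O[Si](CC)(CC)CC)C(C)C | intermediate
9 | methyl acetoacetate | COC(=O)CC(C)=O | starting material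
10 | methyl 2-diazo-3-oxobutanoate | COC(=O)C(=[N+]=[N-])C(C)=O | intermediate
11 | methyl 2-diazo-3-hydroxybutanoate (racemic) | COC(=O)C(=[N+]=[N-])C(C)O | intermediate
12 | methyl 2-diazobut-3-enoate | COC(=O)C(=[N+]=[N-])C=C | intermediate
13 | methyl (1S,2R)-2-(tert-butyldimethylsilyloxy)-1-ethenyl-2-[(5S)-2-methyl-5-(propan-2-yl)-5-(triethylsilyloxy)cyclopent-1-en-1-yl]cyclopropane-1-carboxylate | COC(=O)[C@]1(C=C)C[C@@]1(O[Si](C)(C)C(C)(C)C)C2=C(C)CC[C@]2(O[Si](CC)(CC)CC)C(C)C | intermediate
14 | methyl (3S,8aR)-4-(tert-butyldimethylsilyloxy)-8a-methyl-3-(propan-2-yl)-3-(triethylsilyloxy)-1,2,3,5,8,8a-hexahydroazulene-6-carboxylate | COC(=O)C1=CC[C@@]2(C)CC[C@](O[Si](CC)(CC)CC)(C(C)C)C2=C(O[Si](C)(C)C(C)(C)C)C1 | intermediate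
15 | [(3S,8aR)-4-(tert-butyldimethylsilyloxy)-8a-methyl-3-(propan-2-yl)-3-(triethylsilyloxy)-1,2,3,5,8,8a-hexahydroazulen-6-yl]methanol | OCC1=CC[C@@]2(C)CC[C@](O[Si](CC)(CC)CC)(C(C)C)C2=C(O[Si](C)(C)C(C)(C)C)C1 | intermediate
16 | [(3S,8aR)-4-(tert-butyldimethylsilyloxy)-8a-methyl-3-(propan-2-yl)-3-(triethylsilyloxy)-1,2,3,5,8,8a-hexahydroazulen-6-yl]methyl methanesulfonate | CS(=O)(=O)OCC1=CC[C@@]2(C)CC[C@](O[Si](CC)(CC)CC)(C(C)C)C2=C(O[Si](C)(C)C(C)(C)C)C1 | intermediate
17 | tert-butyl{[(3S,8aR)-6,8a-dimethyl-3-(propan-2-yl)-3-(triethylsilyloxy)-1,2,3,5,8,8a-hexahydroazulen-4-yl]oxy}dimethylsilane | CC1=CC[C@@]2(C)CC[C@](O[Si](CC)(CC)CC)(C(C)C)C2=C(O[Si](C)(C)C(C)(C)C)C1 | intermediate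
18 | (3S,3aR,8aR)-3-hydroxy-6,8a-dimethyl-3-(propan-2-yl)-2,3,3a,5,8,8a-hexahydroazulen-4(1H)-one | CC1=CC[C@@]2(C)CC[C@](O)(C(C)C)[C@@H]2C(=O)C1 | intermediate
19 | (3S,3aS,4R,8aR)-6,8a-dimethyl-3-(propan-2-yl)-1,2,3,3a,4,5,8,8a-octahydroazulene-3,4-diol | CC1=CC[C@@]2(C)CC[C@](O)(C(C)C)[C@@H]2[C@H](O)C1 | intermediate
20 | 4-acetoxybenzoyl chloride | CC(=O)Oc1ccc(cc1)C(Cl)=O | starting material
21 | (3S,3aS,4R,8aR)-3-hydroxy-6,8a-dimethyl-3-(propan-2-yl)-1,2,3,3a,4,5,8,8a-octahydroazulen-4-yl 4-(acetyloxy)benzoate | CC1=CC[C@@]2(C)CC[C@](O)(C(C)C)[C@@H]2[C@H](OC(=O)c2ccc(OC(C)=O)cc2)C1 | intermediate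
22 | (3S,3aS,4R,8aR)-3-hydroxy-6,8a-dimethyl-3-(propan-2-yl)-1,2,3,3a,4,5,8,8a-octahydroazulen-4-yl 4-hydroxybenzoate | CC1=CC[C@@]2(C)CC[C@](O)(C(C)C)[C@@H]2[C@H](OC(=O)c2ccc(O)cc2)C1 | target

## Summary and risks

Total step count: 16. Longest linear sequence: 13 steps (steps 1–6 and 10–16, from 1).

Steps most likely to fail:

1. Step 10 (key step).
 - What may go wrong: attack of the carbenoid through its vinyl terminus, heterolytic opening of the donor–acceptor cyclopropane before the sigmatropic shift, a slow Cope step at the fully substituted alkene terminus, or a mismatched catalyst/substrate pairing that erodes facial selectivity.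
 - Fallback (ring-closing metathesis in place of cyclopropanation/Cope): setting out from enal 5, addition of 2-methylallylmagnesium chloride (THF, −78 °C) should give dienol F1, and Dess–Martin oxidation the β,γ-unsaturated dienone F2. Hosomi–Sakurai conjugate allylation (allyltrimethylsilane, TiCl4, CH2Cl2, −78 °C) should create C8a by attack anti to the isopropyl group, and α-face protonation of the titanium enolate on work-up should give triene ketone F3. Ring-closing metathesis with the second-generation Grubbs catalyst (CH2Cl2, 40 °C) should close C6=C7 to give bicyclic silyloxy ketone F4. Cleavage of its triethylsilyl ether with HF·pyridine comes back to the route at 18.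

2. Step 13.
 - What may go wrong: loss of the C3a configuration by enolisation of the free β-hydroxy ketone, retro-aldol cleavage or dehydration of the tertiary aldol during the double desilylation, or incomplete cleavage of the hindered triethylsilyl ether.
 - Fallback (stepwise unmasking with reagent-controlled reduction in place of the hydroxyl-directed one): setting out from 17, one equivalent of Bu4NF buffered with AcOH (THF, −20 °C) should cleave only the silyl enol ether and give bicyclic silyloxy ketone F4 (the compound also reached in the fallback above). Li(sBu)3BH (THF, −78 °C) should add hydride from the open α face to give silyloxy alcohol F5. Removal of the tertiary triethylsilyl ether last with HF·pyridine comes back to the route at 19.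

3. Step 12.
 - What may go wrong: SN2′ hydride delivery with transposition of the alkene to the exocyclic position, or ionisation of the allylic mesylate with transannular capture by the silyl enol ether.
 - Fallback (π-allyl chemistry in place of direct displacement): setting out from 15, acetylation (Ac2O, pyridine, DMAP) should give allylic acetate F6. Reduction with LiEt3BH catalysed by Pd(PPh3)4 (zerovalent palladium, THF, rt), in which hydride attacks the less hindered exocyclic terminus of the allyl complex of divalent palladium, comes back to the route at 17.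

Further compounds

F1 | step 10 | 3-methyl-1-[(5S)-2-methyl-5-(propan-2-yl)-5-(triethylsilyloxy)cyclopent-1-en-1-yl]but-3-en-1-ol (both carbinol epimers) | CC(=C)CC(O)C1=C(C)CC[C@]1(O[Si](CC)(CC)CC)C(C)C
F2 | step 10 | 3-methyl-1-[(5S)-2-methyl-5-(propan-2-yl)-5-(triethylsilyloxy)cyclopent-1-en-1-yl]but-3-en-1-one | CC(=C)CC(=O)C1=C(C)CC[C@]1(O[Si](CC)(CC)CC)C(C)C
F3 | step 10 | 3-methyl-1-[(1R,2R,5S)-2-methyl-2-(prop-2-en-1-yl)-5-(propan-2-yl)-5-(triethylsilyloxy)cyclopentyl]but-3-en-1-one | C=CC[C@@]1(C)CC[C@](O[Si](CC)(CC)CC)(C(C)C)[C@@H]1C(=O)CC(C)=C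
F4 | step 10 | (3S,3aR,8aR)-6,8a-dimethyl-3-(propan-2-yl)-3-(triethylsilyloxy)-2,3,3a,5,8,8a-hexahydroazulen-4(1H)-one | CC1=CC[C@@]2(C)CC[C@](O[Si](CC)(CC)CC)(C(C)C)[C@@H]2C(=O)C1
F5 | step 13 | (3S,3aS,4R,8aR)-6,8a-dimethyl-3-(propan-2-yl)-3-(triethylsilyloxy)-1,2,3,3a,4,5,8,8a-octahydroazulen-4-ol | CC1=CC[C@@]2(C)CC[C@](O[Si](CC)(CC)CC)(C(C)C)[C@@H]2[C@H](O)C1
F6 | step 12 | [(3S,8aR)-4-(tert-butyldimethylsilyloxy)-8a-methyl-3-(propan-2-yl)-3-(triethylsilyloxy)-1,2,3,5,8,8a-hexahydroazulen-6-yl]methyl acetate | CC(=O)OCC1=CC[C@@]2(C)CC[C@](O[Si](CC)(CC)CC)(C(C)C)C2=C(O[Si](C)(C)C(C)(C)C)C1
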